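**Retrosynthetic overview**

- The target as drawn is an endo,endo (diaxial) 2,6-diaryl furofuran (rings D and E), all-S at C7, C8, C7' and C8'. Its ring B is fused to a cis-(2S,3S)-2-aryl-3-hydroxymethyl-2,3-dihydrofuran (ring F). Both arrays are contra-thermodynamic, so every ring is closed kinetically and without acid.
- Ring F (O1-C2-C3-C3a-C7a) is cut at C2-C3. The forward reaction is a diastereoselective dirhodium-carbene 1,5 C-H insertion of aryldiazoacetate 19. The ester is the CH2OH group at a higher oxidation level and is reduced afterwards.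
- Enabling feature: C2 is flanked by O1 and by the electron-rich ring C. It lies 1,5 to C3, which sits on C3a, ortho to the O1-bearing C7a of ring B. As a CH2 it is the benzylic carbon of a vanillyl-type ether that protects the ring B phenol from step 1 on and is then absorbed into the skeleton.
- The diazoacetate comes from aryl iodide 16 by Negishi-Reformatsky coupling and diazo transfer. Rings D and E come from dimesylate 13 by a double Williamson closure that touches no stereocenter.
- C7'/C8' come from a D-proline anti cross-aldol, and C7/C8 from an anti aldol of a temporary butyrolactone. Ring order: temporary lactone (opened again), then D and E together, then F last.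

Key step: step 11

Assumption: the sense of induction of Rh2(PTTL)4 is taken from the accepted pocket model of this catalyst family (S ligands lead to 2R, R ligands to 2S). Should the substrate answer in the opposite sense, the mirror-image catalyst Rh2(S-PTTL)4 is used and nothing else changes.

Notation:
- Ar-A = 4-(benzyloxy)-3-methoxyphenyl (ring A).
- Ar-B = 4-{[4-(benzyloxy)-3-methoxyphenyl]methoxy}-3-iodo-5-methoxyphenyl (ring B carrying the ring C benzyl ether).
- C7-C9 is the ring A half and C7'-C9' the ring B half.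
- TBS = tert-butyldimethylsilyl; Ms = methanesulfonyl.

**Step 1**
Reactants: 1 5-iodovanillin; 2 4-(benzyloxy)-3-methoxybenzyl alcohol
Product: 3 4-{[4-(benzyloxy)-3-methoxyphenyl]methoxy}-3-iodo-5-methoxybenzaldehyde (Ar-B-CHO)
Conditions: PPh3, DIAD, THF, 0 °C to rt
Reagents that add atoms: none
Why: Mitsunobu etherification, in which the acidic, doubly ortho-substituted phenol of 1 is alkylated by the activated primary benzylic alcohol under neutral conditions that spare the aldehyde and the iodide, with no stereocenter formed.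

**Step 2**
Reactants: 3 Ar-B-CHO; 4 methyl 4-oxobutanoate
Product: 7 (4S)-4-[(S)-hydroxy(Ar-B)methyl]oxolan-2-one, via anti aldol aldehyde 5 (not isolated), via dihydroxy ester 6 (not isolated)
Conditions: D-proline (20 mol %), DMF, 4 °C, slow addition of 4; then MeOH, NaBH4, 0 °C; aq NH4Cl
Reagents that add atoms: none
Why: Proline-enamine direct cross-aldol, in which the E-enamine of 4 adds to the non-enolisable aldehyde 3 in the hydrogen-bonded chair to give the anti aldol with C8' and C7' fixed by D-proline (3R,4S in 5), after which reduction of the formyl group in the same flask prevents epimerisation and the primary alcohol lactonises in preference to the benzylic one, which would give the strained cis-4,5-disubstituted lactone.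

**Step 3**
Reactants: 7 hydroxy lactone
Product: 8 (4S)-4-[(S)-(TBSO)(Ar-B)methyl]oxolan-2-one
Conditions: TBSOTf, 2,6-lutidine, CH2Cl2, 0 °C
Reagents that add atoms: tert-butyldimethylsilyl triflate, CC(C)(C)[Si](C)(C)OS(=O)(=O)C(F)(F)F
Why: Silylation with the triflate and a hindered pyridine base caps the hindered benzylic alcohol, so that only the lactone alpha position is deprotonated in step 4 and O7' is stored as a latent alkoxide, with no stereocenter touched.

**Step 4**
Reactants: 8 silyloxy lactone; 9 4-(benzyloxy)-3-methoxybenzaldehyde (O-benzylvanillin)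
Product: 10 (3R,4S)-3-[(S)-hydroxy(Ar-A)methyl]-4-[(S)-(TBSO)(Ar-B)methyl]oxolan-2-one
Conditions: LiN(SiMe3)2, THF, -78 °C; 9, -78 °C; AcOH/THF quench at -78 °C
Reagents that add atoms: none
Why: Lithium-enolate aldol addition through a Zimmerman-Traxler chair, in which the ring-locked E(O)-enolate of 8 reacts on the face anti to the bulky C8' substituent (C8, trans) and holds ring A equatorial in the chair (C7, anti aldol, S), while the cold acidic quench forestalls retro-aldol equilibration.

**Step 5**
Reactants: 10 aldol lactone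
Product: 11 (3R,4S)-3-[(S)-(TBSO)(Ar-A)methyl]-4-[(S)-(TBSO)(Ar-B)methyl]oxolan-2-one
Conditions: TBSOTf, 2,6-lutidine, CH2Cl2, -20 to 0 °C
Reagents that add atoms: tert-butyldimethylsilyl triflate, CC(C)(C)[Si](C)(C)OS(=O)(=O)C(F)(F)F
Why: Base-buffered silylation masks the second, ionisation-prone benzylic alcohol, so that after reduction the primary hydroxyls are the only free ones, and it blocks retro-aldol cleavage without touching a stereocenter.

**Step 6**
Reactants: 11 bis-silyl lactone
Product: 12 (2S,3S)-2-[(S)-(TBSO)(Ar-A)methyl]-3-[(S)-(TBSO)(Ar-B)methyl]butane-1,4-diol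
Conditions: LiBH4, THF, MeOH (cat.), 0 °C to rt
Reagents that add atoms: none
Why: Borohydride reduction opens the temporary lactone to the 1,4-diol and frees C9 and C9' as primary alcohols, LiBH4 being chosen because it spares the aryl iodide and the silyl and benzyl ethers, with no stereocenter touched.

**Step 7**
Reactants: 12 diol
Product: 13 (2S,3S)-2-[(S)-(TBSO)(Ar-A)methyl]-3-[(S)-(TBSO)(Ar-B)methyl]butane-1,4-diyl dimethanesulfonate
Conditions: MsCl, Et3N, CH2Cl2, -20 to 0 °C
Reagents that add atoms: methanesulfonyl chloride, CS(=O)(=O)Cl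
Why: Sulfonylation via sulfene is fast enough at low temperature to convert both primary alcohols, the only free hydroxyls, before a monomesylate can cyclise to the unwanted 9,9'-ether.

**Step 8**
Reactants: 13 dimesylate
Product: 16 endo,endo-furofuran iodide (1S,3aS,4S,6aS)-1-(Ar-A)-4-(Ar-B)tetrahydro-1H,3H-furo[3,4-c]furan, via diol dimesylate 14 (not isolated), via monocyclic mesylate 15 (not isolated)
Conditions: Bu4NF (1 M in THF, excess), THF, 0 to 45 °C
Reagents that add atoms: none
Why: Fluoride unmasks the two benzylic alkoxides and each displaces the primary mesylate four atoms away (double intramolecular Williamson etherification, twice 5-exo-tet), so only O-Si and primary C-O bonds are touched, C7, C8, C7' and C8' are carried over with retention, and the anti,anti array becomes the endo,endo bicycle with no acid present to epimerise it.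

**Step 9**
Reactants: 16 furofuran iodide; 17 (2-ethoxy-2-oxoethyl)zinc bromide
Product: 18 ethyl 2-{ring B aryl}acetate (iodine of 16 replaced by CH2CO2Et)
Conditions: Pd2(dba)3 (2.5 mol %), XPhos, THF, 55 °C
Reagents that add atoms: none
Why: Negishi-type coupling of a Reformatsky reagent, in which oxidative addition of the zerovalent palladium catalyst into the C-I bond, transmetalation from the weakly basic zinc enolate and reductive elimination install the acetate arm under conditions too mild to disturb the benzylic ethers or any stereocenter.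

**Step 10**
Reactants: 18 arylacetate
Product: 19 ethyl 2-diazo-2-{ring B aryl}acetate
Conditions: p-ABSA, DBU, MeCN, 0 °C to rt
Reagents that add atoms: 4-acetamidobenzenesulfonyl azide, CC(=O)Nc1ccc(cc1)S(=O)(=O)N=[N+]=[N-]
Why: Regitz diazo transfer to the only acidic C-H position of the molecule, a standard preparation of aryldiazoacetates bearing an ortho benzyloxy group, under basic conditions that are harmless to the acid-labile furofuran.

**Step 11**
Reactants: 19 aryldiazoacetate
Product: 20 ethyl (2S,3R)-cis-2-[4-(benzyloxy)-3-methoxyphenyl]-7-methoxy-5-[(1S,3aS,4S,6aS)-4-(Ar-A)tetrahydro-1H,3H-furo[3,4-c]furan-1-yl]-2,3-dihydro-1-benzofuran-3-carboxylate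
Conditions: Rh2(R-PTTL)4, dirhodium tetrakis[N-phthaloyl-(R)-tert-leucinate] (2 mol %), 4 Å MS, toluene, -60 °C, slow addition of 19
Reagents that add atoms: none
Why: The dirhodium tetracarboxylate expels N2 from 19 and binds the resulting donor/acceptor carbene at C3, and this carbene inserts into one of the two O-CH2 hydrogens of the ring C benzyl ether through an asynchronous, hydride-transfer-like three-centre transition state that forms C2-C3 and C3-H in one event. The closest known reaction type is the enantioselective intramolecular 1,5 C-H insertion of 2-(benzyloxy)aryl diazoacetates with phthalimido-amino-acid dirhodium catalysts, which delivers cis-2-aryl-2,3-dihydrobenzofuran-3-carboxylates. Ring F closes by C2-C3 bond formation in the 1,5 mode (five-membered cyclic transition state O1-C2-C3-C3a-C7a), whereas attack of the carbene on O1 would need a four-membered ylide and does not compete. C2 is fixed by the chiral pocket of the R-configured ligands, which exposes one face of the carbene and so selects one of the two diastereotopic benzylic hydrogens, and C3 is fixed in the same transition state, in which ring C and the ester both point away from the catalyst wall, so that the kinetic cis (2S,3R) ester should result. The step needs chemoselectivity over the furofuran O-C-H bonds and the two O-benzyl CH2 groups, secured because none of them can reach C3 across ring B and because dilution and low temperature suppress intermolecular reaction, and it needs facial control independent of the furofuran, secured because the nearest old stereocenter C7' sits meta across the flat ring B and points away from the reacting site. The neutral, cold medium preserves both the endo,endo furofuran and the epimerisable cis ester.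

**Step 12**
Reactants: 20 cis ester
Product: 21 (2S,3S)-cis primary alcohol (CO2Et of 20 reduced to CH2OH, both benzyl ethers retained)
Conditions: iBu2AlH (3 equiv), toluene/CH2Cl2, -78 to -30 °C; Rochelle salt
Reagents that add atoms: none
Why: iBu2AlH is a non-basic hydride donor, so the ester is taken down to the primary alcohol faster than the acidic C3-H can be removed, and the cis relationship of step 11 is then locked because C3 is no longer epimerisable.

**Step 13**
Reactants: 21 dibenzyl ether
Product: 22 target, 4-[(1S,3aS,4S,6aS)-4-[(2S,3S)-2-(4-hydroxy-3-methoxyphenyl)-3-(hydroxymethyl)-7-methoxy-2,3-dihydro-1-benzofuran-5-yl]tetrahydro-1H,3H-furo[3,4-c]furan-1-yl]-2-methoxyphenol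
Conditions: H2 (1 atm), 10 % Pd/C, NaHCO3 (solid buffer), EtOAc/EtOH, rt, stopped after two equivalents of H2
Reagents that add atoms: none
Why: Catalytic hydrogenolysis, in which the unhindered primary ArO-CH2Ph bonds should be cleaved well before the hindered secondary benzylic C-O bonds of rings D, E and F, while the absence of acid and base avoids quinone-methide epimerisation at C2, C7 and C7'.

**Compound list**

1 | 5-iodovanillin (4-hydroxy-3-iodo-5-methoxybenzaldehyde) | COc1cc(C=O)cc(I)c1O | starting material
2 | 4-(benzyloxy)-3-methoxybenzyl alcohol | OCc1ccc(OCc2ccccc2)c(OC)c1 | starting material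
3 | 4-{[4-(benzyloxy)-3-methoxyphenyl]methoxy}-3-iodo-5-methoxybenzaldehyde | COc1cc(C=O)cc(I)c1OCc1ccc(OCc2ccccc2)c(OC)c1 | intermediate
4 | methyl 4-oxobutanoate | COC(=O)CCC=O | starting material
5 | methyl (3R,4S)-3-formyl-4-hydroxy-4-(Ar-B)butanoate (anti aldol, not isolated) | O=C[C@H](CC(=O)OC)[C@H](O)c1cc(OC)c(OCc2ccc(OCc3ccccc3)c(OC)c2)c(I)c1 | intermediate
6 | methyl (3S,4S)-4-hydroxy-3-(hydroxymethyl)-4-(Ar-B)butanoate (not isolated) | OC[C@H](CC(=O)OC)[C@H](O)c1cc(OC)c(OCc2ccc(OCc3ccccc3)c(OC)c2)c(I)c1 | intermediate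
7 | (4S)-4-[(S)-hydroxy(Ar-B)methyl]oxolan-2-one | O=C1OC[C@@H]([C@H](O)c2cc(OC)c(OCc3ccc(OCc4ccccc4)c(OC)c3)c(I)c2)C1 | intermediate
8 | (4S)-4-[(S)-(TBSO)(Ar-B)methyl]oxolan-2-one | O=C1OC[C@@H]([C@H](O[Si](C)(C)C(C)(C)C)c2cc(OC)c(OCc3ccc(OCc4ccccc4)c(OC)c3)c(I)c2)C1 | intermediate
9 | 4-(benzyloxy)-3-methoxybenzaldehyde | COc1cc(C=O)ccc1OCc1ccccc1 | starting material
10 | (3R,4S)-3-[(S)-hydroxy(Ar-A)methyl]-4-[(S)-(TBSO)(Ar-B)methyl]oxolan-2-one | O=C1OC[C@@H]([C@H](O[Si](C)(C)C(C)(C)C)c2cc(OC)c(OCc3ccc(OCc4ccccc4)c(OC)c3)c(I)c2)[C@@H]1[C@H](O)c1ccc(OCc2ccccc2)c(OC)c1 | intermediate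
11 | (3R,4S)-3-[(S)-(TBSO)(Ar-A)methyl]-4-[(S)-(TBSO)(Ar-B)methyl]oxolan-2-one | O=C1OC[C@@H]([C@H](O[Si](C)(C)C(C)(C)C)c2cc(OC)c(OCc3ccc(OCc4ccccc4)c(OC)c3)c(I)c2)[C@@H]1[C@H](O[Si](C)(C)C(C)(C)C)c1ccc(OCc2ccccc2)c(OC)c1 | intermediate
12 | (2S,3S)-2-[(S)-(TBSO)(Ar-A)methyl]-3-[(S)-(TBSO)(Ar-B)methyl]butane-1,4-diol | COc1cc([C@@H](O[Si](C)(C)C(C)(C)C)[C@H](CO)[C@@H](CO)[C@H](O[Si](C)(C)C(C)(C)C)c2cc(OC)c(OCc3ccc(OCc4ccccc4)c(OC)c3)c(I)c2)ccc1OCc1ccccc1 | intermediate
13 | dimethanesulfonate of 12 | COc1cc([C@@H](O[Si](C)(C)C(C)(C)C)[C@H](COS(C)(=O)=O)[C@@H](COS(C)(=O)=O)[C@H](O[Si](C)(C)C(C)(C)C)c2cc(OC)c(OCc3ccc(OCc4ccccc4)c(OC)c3)c(I)c2)ccc1OCc1ccccc1 | intermediate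
14 | desilylated diol dimesylate (not isolated) | COc1cc([C@@H](O)[C@H](COS(C)(=O)=O)[C@@H](COS(C)(=O)=O)[C@H](O)c2cc(OC)c(OCc3ccc(OCc4ccccc4)c(OC)c3)c(I)c2)ccc1OCc1ccccc1 | intermediate
15 | all-cis 2-(Ar-A)-3-(mesyloxymethyl)-4-[(S)-hydroxy(Ar-B)methyl]oxolane (first ring closed, not isolated) | COc1cc([C@H]2OC[C@@H]([C@H](O)c3cc(OC)c(OCc4ccc(OCc5ccccc5)c(OC)c4)c(I)c3)[C@H]2COS(C)(=O)=O)ccc1OCc1ccccc1 | intermediate
16 | (1S,3aS,4S,6aS)-1-(Ar-A)-4-(Ar-B)tetrahydro-1H,3H-furo[3,4-c]furan (endo,endo) | COc1cc([C@H]2OC[C@@H]3[C@H]2CO[C@@H]3c2cc(OC)c(OCc3ccc(OCc4ccccc4)c(OC)c3)c(I)c2)ccc1OCc1ccccc1 | intermediate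
17 | (2-ethoxy-2-oxoethyl)zinc bromide | CCOC(=O)C[Zn]Br | starting material
18 | ethyl arylacetate (I of 16 replaced by CH2CO2Et) | COc1cc([C@H]2OC[C@@H]3[C@H]2CO[C@@H]3c2cc(OC)c(OCc3ccc(OCc4ccccc4)c(OC)c3)c(CC(=O)OCC)c2)ccc1OCc1ccccc1 | intermediate
19 | ethyl aryldiazoacetate | COc1cc([C@H]2OC[C@@H]3[C@H]2CO[C@@H]3c2cc(OC)c(OCc3ccc(OCc4ccccc4)c(OC)c3)c(C(=[N+]=[N-])C(=O)OCC)c2)ccc1OCc1ccccc1 | intermediate
20 | ethyl (2S,3R)-cis-2,3-dihydrobenzofuran-3-carboxylate | COc1cc([C@H]2OC[C@@H]3[C@H]2CO[C@@H]3c2cc(OC)c3c(c2)[C@@H](C(=O)OCC)[C@@H](c2ccc(OCc4ccccc4)c(OC)c2)O3)ccc1OCc1ccccc1 | intermediate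
21 | (2S,3S)-cis-3-hydroxymethyl dibenzyl ether | COc1cc([C@H]2OC[C@@H]3[C@H]2CO[C@@H]3c2cc(OC)c3c(c2)[C@@H](CO)[C@@H](c2ccc(OCc4ccccc4)c(OC)c2)O3)ccc1OCc1ccccc1 | intermediate
22 | CNP0303197.1 | COc1cc([C@H]2OC[C@@H]3[C@H]2CO[C@@H]3c2cc(OC)c3c(c2)[C@@H](CO)[C@@H](c2ccc(O)c(OC)c2)O3)ccc1O | target

Total step count: 13. Longest linear sequence: 13 steps (1 or 2 to 22).

**Steps most likely to fail**

**Step 4.** The simple diastereoselection at C7 may be weak. Boat or open transition states can compete with the chair, and the lithium aldolate can equilibrate by retro-aldol reaction.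
- The fallback sets out from 8 and 9 and comes back at 10.
- The aldol is run without regard to the C7 outcome. The mixture of 10 and its C7 epimer F1 is oxidised with Dess-Martin periodinane (NaHCO3, CH2Cl2) to the single beta-keto lactone F2.
- In F2, C8 stays trans to the C8' substituent by equilibration.
- Noyori asymmetric transfer hydrogenation with RuCl[(S,S)-TsDPEN](p-cymene) in HCO2H/Et3N then sets C7 (S) under catalyst control and returns 10.

**Step 8.** The closure to the strained all-cis ring may be slow. In that case Grob-type fragmentation of the gamma-mesyloxy alkoxide, or displacement of mesylate by fluoride, may take over.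
- The fallback sets out from 12 and comes back at 16. It replaces substitution by hemiacetal formation and ionic reduction.
- Buffered Dess-Martin oxidation of 12 gives the dialdehyde F3.
- Pyridine-buffered HF·pyridine in THF at 0 °C removes both silyl groups. Each benzylic hydroxyl then adds to the aldehyde four atoms away to give the bis-lactol F4 (anomeric mixture).
- Et3SiH with BF3·OEt2 in CH2Cl2 at -78 °C reduces both lactol carbons through non-benzylic oxocarbenium ions. At that temperature these form far more readily than the benzylic C-O bonds ionise.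

**Step 11.** The very electron-rich ring C may push the insertion into a stepwise hydride-transfer pathway. This would leak into the trans manifold or weaken the facial bias.
- The fallback sets out from 19 and comes back at 20. It separates the two stereochemical tasks.
- 19 is decomposed with Rh2(DOSP)4, dirhodium tetrakis[N-(4-dodecylbenzenesulfonyl)prolinate], in the enantiomeric form that gives 2S. The trans ester F5 is accepted.
- F5 is deprotonated with LiN(iPr)2 in THF at -78 °C to the planar exocyclic enolate. Its C2-O1 bond lies in the ring plane and is poorly aligned for elimination.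
- Kinetic protonation with 2,6-di-tert-butyl-4-methylphenol on the face anti to ring C places the ester cis to ring C and gives 20.

**Further compounds**

F1 | step 4 | C7 epimer of 10 (syn aldol, 7R) | O=C1OC[C@@H]([C@H](O[Si](C)(C)C(C)(C)C)c2cc(OC)c(OCc3ccc(OCc4ccccc4)c(OC)c3)c(I)c2)[C@@H]1[C@@H](O)c1ccc(OCc2ccccc2)c(OC)c1
F2 | step 4 | beta-keto lactone (3-aroyl lactone, trans) | O=C1OC[C@@H]([C@H](O[Si](C)(C)C(C)(C)C)c2cc(OC)c(OCc3ccc(OCc4ccccc4)c(OC)c3)c(I)c2)[C@@H]1C(=O)c1ccc(OCc2ccccc2)c(OC)c1
F3 | step 8 | dialdehyde from 12 | COc1cc([C@@H](O[Si](C)(C)C(C)(C)C)[C@H](C=O)[C@@H](C=O)[C@H](O[Si](C)(C)C(C)(C)C)c2cc(OC)c(OCc3ccc(OCc4ccccc4)c(OC)c3)c(I)c2)ccc1OCc1ccccc1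
F4 | step 8 | bis-lactol (furofuran-3,6-diol, anomeric mixture) | COc1cc([C@H]2OC(O)[C@@H]3[C@H]2C(O)O[C@@H]3c2cc(OC)c(OCc3ccc(OCc4ccccc4)c(OC)c3)c(I)c2)ccc1OCc1ccccc1
F5 | step 11 | trans ester (2S,3S) | COc1cc([C@H]2OC[C@@H]3[C@H]2CO[C@@H]3c2cc(OC)c3c(c2)[C@H](C(=O)OCC)[C@@H](c2ccc(OCc4ccccc4)c(OC)c2)O3)ccc1OCc1ccccc1
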